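**Assumptions (one line each):**
- The target is the 2,3‑trans (2R,3R) dihydroflavonol, as the SMILES gives (I checked the CIP descriptors).
- (S)‑Liquiritigenin, the licorice flavanone, is bought as the chiral starting material. (2S)‑Flavanone has the same spatial arrangement at C2 as a (2R)‑dihydroflavonol, because the CIP priorities of C3 and the aryl group swap when the 3‑OH is added.

## Retrosynthetic overview
- The target is the free 3‑OH compound, obtained by removing a TBS group from a 3‑O‑TBS dihydroflavonol that carries both C‑prenyl groups.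
- Both C–prenyl bonds (C8 and C3′) come from one double aromatic Claisen [3,3] rearrangement of bis(1,1‑dimethylallyl) aryl ethers. Those ethers come from bis(1,1‑dimethylpropargyl) ethers by Lindlar reduction.
- The propargyl ethers also protect the two phenols during the C3 oxygenation (Rubottom‑type oxidation of the flavanone silyl enol ether).
- C3 is set trans to the C2 aryl group by substrate control from the purchased C2 stereocenter.
- No ring is formed: the chromanone ring is already in the starting material, and the only cyclic events are the two six‑membered [3,3] transition states.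

## Route

**Step 1**
Reactants: 1 (S)‑liquiritigenin; 2 3‑chloro‑3‑methylbut‑1‑yne
Product: 3 (2S)‑7‑(2‑methylbut‑3‑yn‑2‑yloxy)‑2‑[4‑(2‑methylbut‑3‑yn‑2‑yloxy)phenyl]chroman‑4‑one
Conditions: 2 (4 equiv), K2CO3, KI (cat.), CuI (cat.), acetone, 50 °C
Reagents that add atoms: 3‑chloro‑3‑methylbut‑1‑yne, CC(C)(Cl)C#C (adds the CMe2C≡CH group at each phenolic O)
Why: Cu‑assisted O‑alkylation of the phenoxides by the tertiary propargyl chloride gives both aryl propargyl ethers. The mild carbonate base leaves the flavanone C2 stereocenter intact.

**Step 2**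
Reactants: 3; 4 TBSOTf
Product: 5 (2S)‑4‑(tert‑butyldimethylsilyloxy)‑2H‑chromene (flavene TBS enol ether) bearing the two propargyl ethers
Conditions: 4 (1.5 equiv), Et3N, CH2Cl2, 0 °C
Reagents that add atoms: TBSOTf, CC(C)(C)[Si](C)(C)OS(=O)(=O)C(F)(F)F (adds TBS)
Why: Soft silyl‑triflate/amine enolization traps the C3 enol without touching C2, so the stereocenter stays sp3 and is not racemized through ring opening.

**Step 3**
Reactants: 5; 6 dimethyldioxirane (DMDO)
Product: 7 (2R,3R)‑3‑(TBS‑oxy)‑7‑(2‑methylbut‑3‑yn‑2‑yloxy)‑2‑[4‑(2‑methylbut‑3‑yn‑2‑yloxy)phenyl]chroman‑4‑one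
Conditions: 6 (about 1.1 equiv, 0.08 M in acetone), CH2Cl2, –78 → 0 °C
Reagents that add atoms: DMDO, CC1(C)OO1 (adds one O)
Why: This is a Rubottom oxidation. DMDO epoxidizes the electron‑rich enol ether on the face anti to the C2 aryl group. The silyloxy epoxide opens and the silyl group migrates, giving the 3‑OTBS ketone with OH trans to the aryl group, i.e. 2,3‑trans (2R,3R). The electron‑poor alkynes are untouched at –78 °C.

**Step 4**
Reactants: 7
Product: 8 (2R,3R)‑3‑OTBS‑7‑(2‑methylbut‑3‑en‑2‑yloxy)‑2‑[4‑(2‑methylbut‑3‑en‑2‑yloxy)phenyl]chroman‑4‑one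
Conditions: H2 (1 atm), Lindlar catalyst, quinoline, EtOAc, rt
Reagents that add atoms: none (H2 only)
Why: Poisoned Pd stops at the alkene stage, converting each tertiary propargyl ether into a 1,1‑dimethylallyl ether. The ketone, benzylic aryl ether and TBS ether survive, and the stereocenters are not involved.

**Step 5 (key step)**
Reactants: 8
Product: 9 (2R,3R)‑3‑OTBS‑3′,8‑diprenyl‑7,4′‑dihydroxyflavanone (the 3‑O‑TBS ether of the target)
Conditions: xylenes, BHT (cat.), 140 °C, sealed tube, Ar
Reagents that add atoms: none
Why: Double aromatic Claisen [3,3] rearrangement. A 1,1‑dimethylallyl aryl ether delivers its terminal CH2 to the ortho carbon, so the ether O–CMe2–CH=CH2 becomes an ortho‑CH2–CH=CMe2 (normal prenyl) group. The 7‑O ether goes to C8 (the C7–C8 bond has more double‑bond character), and the 4′‑O ether goes to C3′. Neutral thermal conditions avoid base‑mediated C2/C3 epimerization, and the stereocenters are remote from the reacting atoms.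

**Step 6**
Reactants: 9
Product: 10 3‑Hydroxyglabrol, (2R,3R)‑3,7,4′‑trihydroxy‑3′,8‑diprenylflavanone
Conditions: HF·pyridine, pyridine, THF, 0 °C → rt
Reagents that add atoms: none
Why: Buffered fluoride cleaves the secondary TBS ether. Basic fluoride is avoided because it could open the ring through the C3 enolate. The prenyl groups and free phenols tolerate these mildly acidic, buffered conditions.

## Checks carried out
- **Structure:** The final product has the 7‑OH, the 8‑prenyl group, a 3′‑prenyl‑4′‑OH B ring, the C4 ketone, a 3‑OH and a 2‑aryl group, as in the target SMILES.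
- **Stereochemistry:** The C2 SMILES symbol is unchanged from 1 through 10 (allowing for the reordering of neighbors). C3 is set once, in Step 3, and is not touched afterwards.
- **Atom count:** C15H12O4 (1) → C25H24O4 (3) → C31H38O4Si (5) → C31H38O5Si (7) → C31H42O5Si (8) → C31H42O5Si (9, an isomer of 8) → C25H28O5 (10). This matches the target formula.
- **Protecting groups:** The propargyl/allyl ethers act as phenol protection through Steps 2–4 and then become the prenyl groups in Step 5.

## Compound list
1 | (S)‑liquiritigenin, (2S)‑7‑hydroxy‑2‑(4‑hydroxyphenyl)chroman‑4‑one | O=C1C[C@@H](c2ccc(O)cc2)Oc2cc(O)ccc12 | starting material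
2 | 3‑chloro‑3‑methylbut‑1‑yne | CC(C)(Cl)C#C | starting material (reagent)
3 | bis(1,1‑dimethylpropargyl) ether of 1 | C#CC(C)(C)Oc1ccc(cc1)[C@@H]2CC(=O)c3ccc(OC(C)(C)C#C)cc3O2 | intermediate
4 | tert‑butyldimethylsilyl triflate | CC(C)(C)[Si](C)(C)OS(=O)(=O)C(F)(F)F | starting material (reagent)
5 | 4‑OTBS flavene (silyl enol ether of 3) | C#CC(C)(C)Oc1ccc(cc1)[C@@H]2C=C(O[Si](C)(C)C(C)(C)C)c3ccc(OC(C)(C)C#C)cc3O2 | intermediate
6 | dimethyldioxirane | CC1(C)OO1 | starting material (reagent)
7 | (2R,3R)‑3‑OTBS dihydroflavonol bis‑propargyl ether | C#CC(C)(C)Oc1ccc(cc1)[C@H]2Oc3cc(OC(C)(C)C#C)ccc3C(=O)[C@@H]2O[Si](C)(C)C(C)(C)C | intermediate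
8 | (2R,3R)‑3‑OTBS dihydroflavonol bis(1,1‑dimethylallyl) ether | C=CC(C)(C)Oc1ccc(cc1)[C@H]2Oc3cc(OC(C)(C)C=C)ccc3C(=O)[C@@H]2O[Si](C)(C)C(C)(C)C | intermediate
9 | 3‑O‑TBS‑3‑hydroxyglabrol | CC(C)=CCc1cc(ccc1O)[C@H]2Oc3c(ccc(O)c3CC=C(C)C)C(=O)[C@@H]2O[Si](C)(C)C(C)(C)C | intermediate
10 | 3‑hydroxyglabrol | CC(C)=CCc1cc([C@H]2Oc3c(ccc(O)c3CC=C(C)C)C(=O)[C@@H]2O)ccc1O | target

## Totals
Total steps: 6. Longest linear sequence: 6.

## Three steps most likely to fail
1. **Step 5 (double Claisen).** Possible problems are C6 versus C8 regioselectivity on the A ring, competing ionization or cyclization of the tertiary allyl ether (to dihydrobenzofurans or chromans), and incomplete conversion. *Fallback:* drop the sigmatropic installation. Protect the phenols as MOM ethers, brominate or iodinate C8 and C3′ regioselectively, and couple with a prenylzinc or prenylboron reagent.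
2. **Step 3 (Rubottom oxidation).** Diastereoselectivity may be below full trans, or DMDO may oxidize the allyl or propargyl ether side chains. *Fallback:* start from commercial (+)‑taxifolin, which already has 2R,3R. Protect it, remove the 5‑OH and 3′‑OH through their aryl triflates by Pd/formate reduction and cross‑couple, then continue from the phenol stage. This is longer but sets C3 without an oxidation.
3. **Step 1 (bis‑propargylation).** Partial racemization of the base‑sensitive 5‑deoxyflavanone C2, C‑alkylation, or mono‑etherification are all possible. *Fallback:* change the protection strategy. Make the bis‑MOM ether of 1 and use the Step 2–3 sequence on it. Then build the tertiary allyl aryl ethers after removing the MOM groups, with a Lewis‑acid‑promoted coupling of 2‑methylbut‑3‑en‑2‑yl trichloroacetimidate, and carry on to Step 5.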